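**Retrosynthetic overview**

1. Both prenyl groups (C8 of ring A, C3' of ring B) are disconnected last to the 7-O- and 4'-O-(1,1-dimethylallyl) ethers (double aromatic Claisen). Until then they are carried as oxidant-inert 1,1-dimethylpropargyl ethers, which also protect both phenols.
2. Ring C is opened at C2–C3 to an achiral benzyl aryl ether. C2–H is benzylic to ring B, para to the C4' oxygen and alpha to the ring oxygen O1, so it can leave as hydride to give an oxocarbenium/para-quinone-methide-type cation. C3, between the C4 carbonyl and its own oxygen, is offered as the copper-bound enolate of an allyl beta-keto ester; the ester and the O-protecting group leave together in one palladium step.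
3. The alpha-oxygenated beta-keto ester comes from a Chan rearrangement of the glycolate ester of 2,4-dihydroxybenzoic acid. O1–C2 comes from a Mitsunobu etherification with the ring B benzyl alcohol (from 4-hydroxybenzaldehyde).
4. Ring order: rings A and B are bought; ring C is the only ring made (step 8), with both stereocentres.

Key step: step 8

Remark: flavanone numbering (O1, C2, C3, C4, C4a–C8a; ring B C1'–C6') is used for all intermediates; 10 and 11 are racemic at the carbon that becomes C3, which is planar in the enolate of step 8.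

**Route**

Step 1
Reactants: 1 4-hydroxybenzaldehyde; 2 3-chloro-3-methylbut-1-yne
Product: 3 4-[(2-methylbut-3-yn-2-yl)oxy]benzaldehyde
Conditions: K2CO3, KI (cat.), CuI (cat.), acetone, 55 °C
Reagents that add atoms: none
Why: Copper-assisted Williamson-type O-alkylation of the phenoxide with the tertiary propargylic chloride is the standard entry to aryl 1,1-dimethylpropargyl ethers, and the aldehyde is inert.

Step 2
Reactants: 3 4-[(2-methylbut-3-yn-2-yl)oxy]benzaldehyde
Product: 4 {4-[(2-methylbut-3-yn-2-yl)oxy]phenyl}methanol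
Conditions: NaBH4, MeOH, 0 °C
Reagents that add atoms: none
Why: Borohydride reduction of the aldehyde is chemoselective, and the alkyne and the tertiary ether do not react.

Step 3
Reactants: 5 2,4-dihydroxybenzoic acid; 6 allyl bromoacetate
Product: 7 2-(allyloxy)-2-oxoethyl 2,4-dihydroxybenzoate
Conditions: KHCO3, DMF, rt
Reagents that add atoms: none
Why: Hydrogen carbonate deprotonates only the carboxylic acid, so SN2 alkylation by the alpha-bromo ester should give the glycolate ester and leave both phenols free.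

Step 4
Reactants: 7 2-(allyloxy)-2-oxoethyl 2,4-dihydroxybenzoate; 2 3-chloro-3-methylbut-1-yne
Product: 8 2-(allyloxy)-2-oxoethyl 2-hydroxy-4-[(2-methylbut-3-yn-2-yl)oxy]benzoate
Conditions: K2CO3, KI (cat.), CuI (cat.), acetone, 50 °C
Reagents that add atoms: none
Why: The same copper-assisted propargylation should take place only at the more acidic, non-chelated 4-hydroxyl, because the 2-hydroxyl is hydrogen-bonded to the ester carbonyl.

Step 5
Reactants: 8 2-(allyloxy)-2-oxoethyl 2-hydroxy-4-[(2-methylbut-3-yn-2-yl)oxy]benzoate; 4 {4-[(2-methylbut-3-yn-2-yl)oxy]phenyl}methanol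
Product: 9 2-(allyloxy)-2-oxoethyl 4-[(2-methylbut-3-yn-2-yl)oxy]-2-({4-[(2-methylbut-3-yn-2-yl)oxy]phenyl}methoxy)benzoate
Conditions: PPh3, DIAD, THF, 0 °C → rt
Reagents that add atoms: none
Why: Mitsunobu etherification of the salicylate hydroxyl with the primary benzylic alcohol forms the O1–C2 bond under neutral conditions that spare the activated glycolate ester.

Step 6
Reactants: 9 2-(allyloxy)-2-oxoethyl 4-[(2-methylbut-3-yn-2-yl)oxy]-2-({4-[(2-methylbut-3-yn-2-yl)oxy]phenyl}methoxy)benzoate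
Product: 10 allyl 2-hydroxy-3-[4-[(2-methylbut-3-yn-2-yl)oxy]-2-({4-[(2-methylbut-3-yn-2-yl)oxy]phenyl}methoxy)phenyl]-3-oxopropanoate (racemic)
Conditions: LiN(i-Pr)2 (4.5 equiv), THF, −78 °C; AcOH quench at −78 °C
Reagents that add atoms: none
Why: In the Chan rearrangement the glycolate enolate attacks the aroyl carbonyl (3-exo-trig) and the epoxide alkoxide opens to the alpha-hydroxy beta-keto ester, which creates the C3–C4 bond with C3 already oxygenated; the excess base covers the two acetylenic C–H bonds and the second deprotonation of the product.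

Step 7
Reactants: 10 allyl 2-hydroxy-3-[4-[(2-methylbut-3-yn-2-yl)oxy]-2-({4-[(2-methylbut-3-yn-2-yl)oxy]phenyl}methoxy)phenyl]-3-oxopropanoate
Product: 11 allyl 2-{[(allyloxy)carbonyl]oxy}-3-[4-[(2-methylbut-3-yn-2-yl)oxy]-2-({4-[(2-methylbut-3-yn-2-yl)oxy]phenyl}methoxy)phenyl]-3-oxopropanoate (racemic)
Conditions: allyl chloroformate, pyridine, CH2Cl2, 0 °C
Reagents that add atoms: allyl chloroformate, C=CCOC(=O)Cl
Why: O-acylation of the secondary hydroxyl to the allyl carbonate shields the reductone-like alpha-hydroxy beta-keto ester from oxidation by DDQ and by divalent copper, and puts on a group that leaves in the same palladium step as the ester.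

Step 8
Reactants: 11 allyl 2-{[(allyloxy)carbonyl]oxy}-3-[4-[(2-methylbut-3-yn-2-yl)oxy]-2-({4-[(2-methylbut-3-yn-2-yl)oxy]phenyl}methoxy)phenyl]-3-oxopropanoate
Product: 13 allyl (2R,3R)-3-{[(allyloxy)carbonyl]oxy}-7-[(2-methylbut-3-yn-2-yl)oxy]-2-{4-[(2-methylbut-3-yn-2-yl)oxy]phenyl}-4-oxochromane-3-carboxylate, via oxocarbenium ion 12 (not isolated)
Conditions: Cu(OTf)2 (10 mol %), chiral t-Bu-bis(oxazoline) [2,2'-(propane-2,2-diyl)bis(4-tert-butyl-4,5-dihydrooxazole)] (12 mol %, the enantiomer that gives the (2R) product), DDQ (1.3 equiv), 4 Å MS, CH2Cl2, −30 → 0 °C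
Reagents that add atoms: none
Why: Proposed new method: DDQ should abstract hydride from the C2–H bond, which is benzylic to ring B, para to its oxygen and alpha to O1, to give the (E)-O-aryl oxocarbenium/para-quinone-methide-type cation 12, while Cu(OTf)2–bis(oxazoline) holds the beta-keto ester as a square-planar chelated enolate that is the only nucleophilic form of the substrate, so that the C2–C3 bond forms inside the chiral complex. The closest known reaction type is the enantioselective cross-dehydrogenative cyclization of ether-tethered beta-keto esters with DDQ and chiral divalent-copper bis(oxazoline) catalysts to tetrahydropyran-4-ones, together with the racemic DDQ cyclizations of benzylic ethers onto enol acetates; new here are the aryl ether oxygen and the alpha-oxygenated, fully substituted enolate carbon. Ring C closes by 6-(enolendo)-endo-trig attack of the enolate carbon C3 on the oxocarbenium carbon C2, equivalent to a disrotatory closure of the O1=C2/C8a=C4a/C4=C3 array. C3 is set by the ligand, whose tert-butyl group shields one face of the chelated enolate, and C2 is set relative to C3 by the (E)-oxocarbenium geometry with the ring B aryl group outside and pseudo-equatorial, which places it trans to the carbonate oxygen; the ligand antipode that gives (2R) is fixed in the first run. The step needs hydride abstraction at C2–H only, which the substrate secures by carrying the future prenyl groups as tertiary propargyl ethers without alpha-hydrogen and by having no C-allyl group, and it needs one diastereomer, because the C2 epimer would end as the enantiomer after step 9 and is therefore removed here by chromatography or crystallization.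

Step 9
Reactants: 13 allyl (2R,3R)-3-{[(allyloxy)carbonyl]oxy}-7-[(2-methylbut-3-yn-2-yl)oxy]-2-{4-[(2-methylbut-3-yn-2-yl)oxy]phenyl}-4-oxochromane-3-carboxylate
Product: 15 (2R,3R)-3-hydroxy-7-[(2-methylbut-3-yn-2-yl)oxy]-2-{4-[(2-methylbut-3-yn-2-yl)oxy]phenyl}chroman-4-one, via hydroxy keto acid 14 (not isolated)
Conditions: Pd(PPh3)4 (5 mol %), morpholine (4 equiv), THF, rt, argon
Reagents that add atoms: none
Why: Zerovalent palladium ionizes both the allyl ester and the allyl carbonate (Tsuji–Trost deallylation with morpholine as allyl acceptor), the alpha-hydroxy beta-keto acid 14 loses CO2, and the enediol ketonizes to the aryl-conjugated C4 ketone, with the amine equilibrating C3 to the more stable 2,3-trans (diequatorial) isomer while C2 is untouched.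

Step 10
Reactants: 15 (2R,3R)-3-hydroxy-7-[(2-methylbut-3-yn-2-yl)oxy]-2-{4-[(2-methylbut-3-yn-2-yl)oxy]phenyl}chroman-4-one
Product: 16 (2R,3R)-3-hydroxy-7-[(2-methylbut-3-en-2-yl)oxy]-2-{4-[(2-methylbut-3-en-2-yl)oxy]phenyl}chroman-4-one
Conditions: H2 (1 atm), Pd/CaCO3 poisoned with Pb(OAc)2 (Lindlar catalyst), quinoline, EtOAc, rt, stopped after two equivalents of H2
Reagents that add atoms: none
Why: Lindlar semihydrogenation should stop both terminal alkynes at the vinyl stage without touching the ketone, the benzylic C2–O1 bond or the stereocentres.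

Step 11
Reactants: 16 (2R,3R)-3-hydroxy-7-[(2-methylbut-3-en-2-yl)oxy]-2-{4-[(2-methylbut-3-en-2-yl)oxy]phenyl}chroman-4-one
Product: 18 3-hydroxyglabrol [(2R,3R)-3,7-dihydroxy-2-[4-hydroxy-3-(3-methylbut-2-en-1-yl)phenyl]-8-(3-methylbut-2-en-1-yl)chroman-4-one], via mono-rearranged phenol 17 (not isolated)
Conditions: xylene, 130 °C, argon
Reagents that add atoms: none
Why: Two aromatic Claisen ([3,3]) rearrangements turn the 1,1-dimethylallyl ethers into ortho-prenyl phenols and free both hydroxyls at once; on ring B the two ortho positions are equivalent, and on ring A C8 should be preferred over C6 because donation from O1 to the C4 carbonyl gives the C7–C8 bond the higher double-bond character, the bias that leads 7-allyloxy- and 7-propargyloxy-chromanones and -coumarins to the angular products.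

**Compound list**

1 | 4-hydroxybenzaldehyde | O=Cc1ccc(O)cc1 | starting material
2 | 3-chloro-3-methylbut-1-yne | C#CC(C)(C)Cl | starting material
3 | 4-[(2-methylbut-3-yn-2-yl)oxy]benzaldehyde | O=Cc1ccc(OC(C)(C)C#C)cc1 | intermediate
4 | {4-[(2-methylbut-3-yn-2-yl)oxy]phenyl}methanol | OCc1ccc(OC(C)(C)C#C)cc1 | intermediate
5 | 2,4-dihydroxybenzoic acid | OC(=O)c1ccc(O)cc1O | starting material
6 | allyl bromoacetate | C=CCOC(=O)CBr | starting material
7 | 2-(allyloxy)-2-oxoethyl 2,4-dihydroxybenzoate | C=CCOC(=O)COC(=O)c1ccc(O)cc1O | intermediate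
8 | 2-(allyloxy)-2-oxoethyl 2-hydroxy-4-[(2-methylbut-3-yn-2-yl)oxy]benzoate | C=CCOC(=O)COC(=O)c1ccc(OC(C)(C)C#C)cc1O | intermediate
9 | 2-(allyloxy)-2-oxoethyl 4-[(2-methylbut-3-yn-2-yl)oxy]-2-({4-[(2-methylbut-3-yn-2-yl)oxy]phenyl}methoxy)benzoate | C=CCOC(=O)COC(=O)c1ccc(OC(C)(C)C#C)cc1OCc1ccc(OC(C)(C)C#C)cc1 | intermediate
10 | allyl 2-hydroxy-3-[4-[(2-methylbut-3-yn-2-yl)oxy]-2-({4-[(2-methylbut-3-yn-2-yl)oxy]phenyl}methoxy)phenyl]-3-oxopropanoate (racemic) | C=CCOC(=O)C(O)C(=O)c1ccc(OC(C)(C)C#C)cc1OCc1ccc(OC(C)(C)C#C)cc1 | intermediate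
11 | allyl 2-{[(allyloxy)carbonyl]oxy}-3-[4-[(2-methylbut-3-yn-2-yl)oxy]-2-({4-[(2-methylbut-3-yn-2-yl)oxy]phenyl}methoxy)phenyl]-3-oxopropanoate (racemic) | C=CCOC(=O)OC(C(=O)OCC=C)C(=O)c1ccc(OC(C)(C)C#C)cc1OCc1ccc(OC(C)(C)C#C)cc1 | intermediate
12 | O-aryl oxocarbenium (para-quinone-methide-type) cation of 11, beta-keto ester held on copper, counter-ion the DDQ hydroquinone anion | C=CCOC(=O)OC(C(=O)OCC=C)C(=O)c1ccc(OC(C)(C)C#C)cc1[O+]=Cc1ccc(OC(C)(C)C#C)cc1 | intermediate (not isolated)
13 | allyl (2R,3R)-3-{[(allyloxy)carbonyl]oxy}-7-[(2-methylbut-3-yn-2-yl)oxy]-2-{4-[(2-methylbut-3-yn-2-yl)oxy]phenyl}-4-oxochromane-3-carboxylate | C#CC(C)(C)Oc1ccc(cc1)[C@H]2Oc3cc(OC(C)(C)C#C)ccc3C(=O)[C@]2(C(=O)OCC=C)OC(=O)OCC=C | intermediate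
14 | (2R,3R)-3-hydroxy-7-[(2-methylbut-3-yn-2-yl)oxy]-2-{4-[(2-methylbut-3-yn-2-yl)oxy]phenyl}-4-oxochromane-3-carboxylic acid | C#CC(C)(C)Oc1ccc(cc1)[C@H]2Oc3cc(OC(C)(C)C#C)ccc3C(=O)[C@]2(C(=O)O)O | intermediate (not isolated)
15 | (2R,3R)-3-hydroxy-7-[(2-methylbut-3-yn-2-yl)oxy]-2-{4-[(2-methylbut-3-yn-2-yl)oxy]phenyl}chroman-4-one | C#CC(C)(C)Oc1ccc(cc1)[C@H]2Oc3cc(OC(C)(C)C#C)ccc3C(=O)[C@@H]2O | intermediate
16 | (2R,3R)-3-hydroxy-7-[(2-methylbut-3-en-2-yl)oxy]-2-{4-[(2-methylbut-3-en-2-yl)oxy]phenyl}chroman-4-one | C=CC(C)(C)Oc1ccc(cc1)[C@H]2Oc3cc(OC(C)(C)C=C)ccc3C(=O)[C@@H]2O | intermediate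
17 | (2R,3R)-3-hydroxy-2-[4-hydroxy-3-(3-methylbut-2-en-1-yl)phenyl]-7-[(2-methylbut-3-en-2-yl)oxy]chroman-4-one (ring B assumed to rearrange first; the order is immaterial) | CC(C)=CCc1cc(ccc1O)[C@H]2Oc3cc(OC(C)(C)C=C)ccc3C(=O)[C@@H]2O | intermediate (not isolated)
18 | 3-hydroxyglabrol, (2R,3R)-3,7-dihydroxy-2-[4-hydroxy-3-(3-methylbut-2-en-1-yl)phenyl]-8-(3-methylbut-2-en-1-yl)chroman-4-one | CC(C)=CCc1cc([C@H]2Oc3c(ccc(O)c3CC=C(C)C)C(=O)[C@@H]2O)ccc1O | target

**Step count and risks**

Total step count: 11. Longest linear sequence: 9 steps (steps 3 to 11, from 2,4-dihydroxybenzoic acid); steps 1 and 2 form the convergent ring B branch.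

Steps most likely to fail:

Step 8. Hydride abstraction may be slow at the electron-poor aryl ether oxygen, DDQ may instead oxidise the electron-rich copper enolate, the enolate may attack through oxygen to a cyclic acetal, or facial and diastereoselectivity may be low. The fallback uses known chemistry and the same C2–C3 ring closure; it sets out from 4 (with 2) and comes back at 15. Commercial 2,4-dihydroxyacetophenone is alkylated at its 4-hydroxyl with 2 (K2CO3, KI, CuI, acetone) to 1-{2-hydroxy-4-[(2-methylbut-3-yn-2-yl)oxy]phenyl}ethan-1-one F1, which is coupled with 4 (PPh3, DIAD) to the benzyl ether ketone F2. Detrifluoroacetylative diazo transfer (LiN(SiMe3)2, CF3CO2CH2CF3, then MsN3, Et3N) should give the diazoketone F3. A chiral dirhodium tetracarboxylate, Rh2(BSP)4 (dirhodium tetrakis[N-(benzenesulfonyl)prolinate]) of the appropriate handedness, at high dilution should effect the precedented enantioselective carbenoid insertion into the benzylic C–H bond of an o-alkoxyaryl diazoketone, closing ring C through C2–C3 to the (2S)-flavanone F4, which is brought to enantiopurity by crystallisation. Soft enolisation (Me3SiOTf, Et3N) gives the silyl enol ether F5, and Rubottom oxidation with dimethyldioxirane anti to the C2 aryl group returns the trans-dihydroflavonol 15.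

Step 6. Deprotonation may be misdirected to the acetylenic C–H bonds, attack of the enolate on the electron-rich aroyl carbonyl may be slow, and the enediolate may be oxidised by air on work-up. The fallback sets out from 9 and comes back at 10. Saponification (LiOH, THF–H2O) gives the benzoic acid F6, 1,1'-carbonyldiimidazole converts it into the imidazolide F7 (not isolated), and crossed Claisen condensation with the lithium enolate of the known reagent allyl (triethylsilyloxy)acetate gives the alpha-silyloxy beta-keto ester F8, which HF·pyridine desilylates to 10.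

Step 11. Regiocontrol between C8 and C6 may be lost in the ring A migration, or the tertiary allyl ether may ionise with loss of the C5 unit. The fallback sets out from 8 and comes back at 18. 8 is brominated para to its free hydroxyl (NBS, MeCN, 0 °C) to the 5-bromo ester F9, which blocks the later C6 position. Steps 5 to 10 are then repeated unchanged: Mitsunobu coupling with 4 to the benzyl ether F10, Chan rearrangement to the alpha-hydroxy beta-keto ester F11, acylation to the allyl carbonate F12, oxidative cyclization to the 6-bromochromanone diester F13, deallylation–decarboxylation to the bromo dihydroflavonol F14, and semihydrogenation to the bis(dimethylallyl) ether F15. The Claisen rearrangement of F15 can reach only C8 on ring A and gives 6-bromo-3-hydroxyglabrol F16, from which bromine is removed by radical hydrodebromination (Bu3SnH, AIBN, PhH, 80 °C) to give 18.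

**Further compounds**

F1 | step 8 | 1-{2-hydroxy-4-[(2-methylbut-3-yn-2-yl)oxy]phenyl}ethan-1-one | CC(=O)c1ccc(OC(C)(C)C#C)cc1O
F2 | step 8 | 1-[4-[(2-methylbut-3-yn-2-yl)oxy]-2-({4-[(2-methylbut-3-yn-2-yl)oxy]phenyl}methoxy)phenyl]ethan-1-one | CC(=O)c1ccc(OC(C)(C)C#C)cc1OCc1ccc(OC(C)(C)C#C)cc1
F3 | step 8 | 2-diazo-1-[4-[(2-methylbut-3-yn-2-yl)oxy]-2-({4-[(2-methylbut-3-yn-2-yl)oxy]phenyl}methoxy)phenyl]ethan-1-one | [N-]=[N+]=CC(=O)c1ccc(OC(C)(C)C#C)cc1OCc1ccc(OC(C)(C)C#C)cc1
F4 | step 8 | (2S)-7-[(2-methylbut-3-yn-2-yl)oxy]-2-{4-[(2-methylbut-3-yn-2-yl)oxy]phenyl}chroman-4-one | C#CC(C)(C)Oc1ccc(cc1)[C@H]2Oc3cc(OC(C)(C)C#C)ccc3C(=O)C2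
F5 | step 8 | (2S)-7-[(2-methylbut-3-yn-2-yl)oxy]-2-{4-[(2-methylbut-3-yn-2-yl)oxy]phenyl}-4-(trimethylsilyloxy)-2H-chromene | C#CC(C)(C)Oc1ccc(cc1)[C@H]2Oc3cc(OC(C)(C)C#C)ccc3C(O[Si](C)(C)C)=C2
F6 | step 6 | 4-[(2-methylbut-3-yn-2-yl)oxy]-2-({4-[(2-methylbut-3-yn-2-yl)oxy]phenyl}methoxy)benzoic acid | OC(=O)c1ccc(OC(C)(C)C#C)cc1OCc1ccc(OC(C)(C)C#C)cc1
F7 | step 6 | (1H-imidazol-1-yl)[4-[(2-methylbut-3-yn-2-yl)oxy]-2-({4-[(2-methylbut-3-yn-2-yl)oxy]phenyl}methoxy)phenyl]methanone | O=C(n1ccnc1)c1ccc(OC(C)(C)C#C)cc1OCc1ccc(OC(C)(C)C#C)cc1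
F8 | step 6 | allyl 3-[4-[(2-methylbut-3-yn-2-yl)oxy]-2-({4-[(2-methylbut-3-yn-2-yl)oxy]phenyl}methoxy)phenyl]-3-oxo-2-(triethylsilyloxy)propanoate (racemic) | C=CCOC(=O)C(O[Si](CC)(CC)CC)C(=O)c1ccc(OC(C)(C)C#C)cc1OCc1ccc(OC(C)(C)C#C)cc1
F9 | step 11 | 2-(allyloxy)-2-oxoethyl 5-bromo-2-hydroxy-4-[(2-methylbut-3-yn-2-yl)oxy]benzoate | C=CCOC(=O)COC(=O)c1cc(Br)c(OC(C)(C)C#C)cc1O
F10 | step 11 | 2-(allyloxy)-2-oxoethyl 5-bromo-4-[(2-methylbut-3-yn-2-yl)oxy]-2-({4-[(2-methylbut-3-yn-2-yl)oxy]phenyl}methoxy)benzoate | C=CCOC(=O)COC(=O)c1cc(Br)c(OC(C)(C)C#C)cc1OCc1ccc(OC(C)(C)C#C)cc1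
F11 | step 11 | allyl 3-[5-bromo-4-[(2-methylbut-3-yn-2-yl)oxy]-2-({4-[(2-methylbut-3-yn-2-yl)oxy]phenyl}methoxy)phenyl]-2-hydroxy-3-oxopropanoate (racemic) | C=CCOC(=O)C(O)C(=O)c1cc(Br)c(OC(C)(C)C#C)cc1OCc1ccc(OC(C)(C)C#C)cc1
F12 | step 11 | allyl 2-{[(allyloxy)carbonyl]oxy}-3-[5-bromo-4-[(2-methylbut-3-yn-2-yl)oxy]-2-({4-[(2-methylbut-3-yn-2-yl)oxy]phenyl}methoxy)phenyl]-3-oxopropanoate (racemic) | C=CCOC(=O)OC(C(=O)OCC=C)C(=O)c1cc(Br)c(OC(C)(C)C#C)cc1OCc1ccc(OC(C)(C)C#C)cc1
F13 | step 11 | allyl (2R,3R)-3-{[(allyloxy)carbonyl]oxy}-6-bromo-7-[(2-methylbut-3-yn-2-yl)oxy]-2-{4-[(2-methylbut-3-yn-2-yl)oxy]phenyl}-4-oxochromane-3-carboxylate | C#CC(C)(C)Oc1ccc(cc1)[C@H]2Oc3cc(OC(C)(C)C#C)c(Br)cc3C(=O)[C@]2(C(=O)OCC=C)OC(=O)OCC=C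
F14 | step 11 | (2R,3R)-6-bromo-3-hydroxy-7-[(2-methylbut-3-yn-2-yl)oxy]-2-{4-[(2-methylbut-3-yn-2-yl)oxy]phenyl}chroman-4-one | C#CC(C)(C)Oc1ccc(cc1)[C@H]2Oc3cc(OC(C)(C)C#C)c(Br)cc3C(=O)[C@@H]2O
F15 | step 11 | (2R,3R)-6-bromo-3-hydroxy-7-[(2-methylbut-3-en-2-yl)oxy]-2-{4-[(2-methylbut-3-en-2-yl)oxy]phenyl}chroman-4-one | C=CC(C)(C)Oc1ccc(cc1)[C@H]2Oc3cc(OC(C)(C)C=C)c(Br)cc3C(=O)[C@@H]2O
F16 | step 11 | (2R,3R)-6-bromo-3,7-dihydroxy-2-[4-hydroxy-3-(3-methylbut-2-en-1-yl)phenyl]-8-(3-methylbut-2-en-1-yl)chroman-4-one | CC(C)=CCc1cc(ccc1O)[C@H]2Oc3c(CC=C(C)C)c(O)c(Br)cc3C(=O)[C@@H]2O
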